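Slow feeding is easily taken to shift the product split whichever reagent is fed, but the west and south-west runs, which differ in Q, end at one split within the scatter.

| setting | east | south-west | west | south | winter | noon | midnight |
|---|---|---|---|---|---|---|---|
| G | 0.50 M | 0.50 M | 0.50 M | 1 M | 0.50 M | 0.50 M | 0.50 M |
| J | 0.80 equiv | 0.80 equiv | 0.80 equiv | 0.80 equiv | 0.800 equiv | 0.800 equiv | 0.800 equiv |
| D | 0.60 equiv | 0.60 equiv | 0.60 equiv | 0.60 equiv | 0.600 equiv | 0.600 equiv (fed, over 8.0 h) | 0.600 equiv |
| Q | 0.90 equiv | 0.45 equiv | 1.8 equiv | 0.90 equiv | 0.900 equiv | 0.900 equiv | 0.900 equiv (fed, over 8.0 h) |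
| remark | run made earlier | run made earlier | run made earlier | run made earlier | everything together at the start | all else is in the flask from the start; the feed brings no volume worth counting | all else is in the flask from the start; the feed brings no volume worth counting |
| time |  |  |  |  | 20 h | 20 h | 20 h |

| run | time / h | Z / % | X / % |
|---|---|---|---|
| east | 1.50 | 15.8 | 3.2 |
| east | 4.00 | 38.8 | 10.4 |
| east | 8.00 | 53.4 | 17.4 |
| east | 12.0 | 57.2 | 20.7 |
| south-west | 2.00 | 20.7 | 1.4 |
| south-west | 4.00 | 39.5 | 6.6 |
| south-west | 10.0 | 55.2 | 15.7 |
| south-west | 25.0 | 59.1 | 21.0 |
| west | 6.00 | 49.4 | 17.3 |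
| west | 12.0 | 57.4 | 20.8 |
| west | 20.0 | 58.1 | 21.2 |
| west | 25.0 | 58.3 | 20.8 |
| south | 3.00 | 32.2 | 17.1 |
| south | 8.00 | 45.7 | 30.6 |
| south | 15.0 | 48.6 | 30.7 |
| south | 25.0 | 48.8 | 30.3 |

(scatter of a reading: 0.5 percentage points)

- the numbers in the tables scatter with a standard deviation of 0.5 percentage points

- the flask that comes out highest in amount of Z, in percent of the G charged; "all alike" if 1.5 percentage points covers them all (winter / noon / midnight / all alike)
- amount of Z at the end, in percent of the G charged, winter
- amount of Z at the end, in percent of the G charged, noon
- amount of Z at the end, in percent of the G charged, midnight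

In the west run, Z and X level off at 79.1% together, close to the 0.80 equiv of J charged, so J is the limiting reagent. Raising Q by a factor of 4.00 leaves the plateau X/Z at 0.357 in the west run against 0.355 in the south-west run, so in these runs Q changes the speed and, within the scatter, not the split. The south run, with more G and so more D in the flask, gives X/Z = 0.621.

Take [D] halfway between charge and end: 0.248 M in the west run and 0.449 M in the south run. X/Z per unit [D] is then 1.44 /M and 1.38 /M, so an unseen intermediate seems to choose between a path through D and a path to Z, with K = 1.41 /M. The branch number N = K[D] is the rate through D divided by the rate to Z at one moment, and with N steady, Z = 79.1%/(1 + N).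

For winter, N = 0.350 and Z = 58.6%. Midnight gets the same figure, since N does not contain Q and the plateau X/Z of the west and south-west runs agree. In noon, [D] climbs from zero instead of drifting down. The east run's shortfall from 79.1% decays, as read from two readings, with a time constant of 3.12 h, which is shorter than the feed of 8.0 h. Weighted by that decay, the ramp offers the intermediate the [D] of 2.88 h into the feed, 0.108 M. K[D] then gives 0.152, the noon branch number, and Z = 68.7%. One number serves here as an average over a changing [D].

The forecast names noon, with 58.3% for winter, 68% for noon and 58.3% for midnight; its noon figure stands below the 68.7% reckoned here, and it holds that “Changing Q alters only how fast X appears, not the final split”.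

Winter gives 58.6%, noon 68.4% and midnight 58.6%, with noon highest.

    G + J → E (k = 0.0590 /M/min)
    Q + L → X (k = 0.0270 /M/min)
    E → Z (k = 0.00500 /min)
    D + E → L (k = 0.00750 /M/min)

Noon's Z of 68.4% stands with X at 11.5%, a ratio of 0.168 against the branch number of 0.152. A neighbouring flask repeats noon with 0.480 equiv of J in place of 0.800 equiv. Taking the same branch number and a plateau total in proportion to J, the reckoning gives Z = 41.2%. That flask gives Z at 41.1%, X at 6.82%, and G left at 52.0%.

All runs were computed for substances that don't exist; noise was put on by code.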